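## The problem

Target 27 is an open-chain monoester of a 1-aryl-2-alkylpropane-1,3-diol, so the task is chain assembly around one stereodiad, not ring construction. C1 is a secondary carbinol bearing a 4-methoxyphenyl ring, C2 bears the (E)-3-(3,4-dimethoxyphenyl)allyl chain, and the C3 oxygen is acylated by (Z)-2-(hydroxymethyl)but-2-enoic acid. Both stereocentres are S and anti to one another. C2 carries no heteroatom and must be set absolutely in a C–C bond-forming step. C1 can then be derived from C2 if the C1 and C3 oxygens are tied into a six-membered ring, where the anti diol corresponds to a trans-4,5-disubstituted 1,3-dioxane. The reverse relay is unattractive because C1 is an ionisable benzylic carbinol. Three groups restrict the chemistry: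
- the 4-methoxybenzylic alcohol, which can ionise, epimerise or eliminate under acid;
- the electron-rich E-styrene, which excludes hydrogenation, ozonolysis, strong oxidants and sensitising light;
- the angelate-type Z-enoate with its free allylic hydroxyl, the less stable geometric isomer, which isomerises under nucleophilic catalysis and can migrate to the C1 hydroxyl under base.

At the end the primary C3 hydroxyl must be acylated while the C1 and side-chain hydroxyls stay free. The enabling feature is that C1 is an oxygen-bearing carbon whose aryl group can be introduced last. With a carboxyl group in place of the aryl ring, C1 becomes the source of an α-oxy radical, and the 1,3-relationship of the C1 and C3 oxygens places that radical at ring C4 of a 2,2-dimethyl-1,3-dioxane, next to the C2 stereocentre at ring C5.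

## Retrosynthesis

**Ester C–O bond.** Target 27 is traced to its silyl ether 26 and then cut at the primary ester into diol 18 and the O-silylated Z-acid 24. This keeps the synthesis convergent and lets the Z-geometry be fixed on a five-carbon fragment. The alternative of building the side chain on the assembled molecule would expose the whole structure to a hydride reagent. The forward reaction must acylate the primary hydroxyl of 18 in the presence of the hindered benzylic one, through mixed anhydride 25, without isomerising the acid.

**Side-chain Cα–CH2OH bond.** Acid 24 comes from ethyl ester 23 and alcohol 22. Alcohol 22 is cut between the α-carbon and the hydroxymethyl carbon into ethyl but-2-ynoate 19 and formaldehyde 20, through the α-aluminated enoate 21. A syn hydrometalation of an alkyne is the most direct source of the less stable Z-isomer; olefination or allylic transposition routes favour the E-isomer. The precursor is a commercial four-carbon ester.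

**C1–aryl bond (key cut).** Diol 18 is the hydrolysis product of acetonide 17. In 17 the bond between ring C4 (target C1) and the 4-methoxyphenyl ring is cut, giving redox-active ester 13 and (4-methoxyphenyl)zinc chloride 16; 16 is made from 4-bromoanisole 14 through Grignard reagent 15. The neighbouring cuts are C1–C2 (an aldol with an aryl aldehyde) and C2–allyl (an alkylation or sigmatropic shift). Both require the acid-sensitive anisyl carbinol to be carried or created under enolate conditions, and both require two stereocentres to be controlled together. The chosen cut removes the anisyl carbinol from every earlier step and erases the configuration at the carboxyl-bearing carbon of 13, so only C2 must be pure. The forward reaction must form the C4–aryl bond trans to the C5 chain and must not touch the styrene.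

**Functional-group adjustments to the redox-active ester.** Ester 13 comes from acid 12, 12 from ethyl ester 11, and 11 from diol ester 10 by ketalisation. No skeletal bond is cut. The forward sequence must close the dioxane faster than the γ-hydroxy ester of 10 lactonises.

**C1–C2 bond.** Diol ester 10 is the reduction product of aldol aldehyde 9, which is cut between the α-carbon of aldehyde 7 and the carbonyl carbon of ethyl glyoxylate 8. This is the only step that sets an absolute configuration. Glyoxylate is a non-enolisable, highly electrophilic acceptor that brings the carboxyl group needed later. An auxiliary-based enolate would add attachment and removal steps. The forward reaction must give the (3R)-aldehyde 9, which becomes the (S)-configured C2 of the target after reduction changes the substituent priorities.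

**Allyl–CH2 bond and the styrene.** Aldehyde 7 comes from ester 6. Ester 6 is cut by a [3,3] shift of ketene acetal 5 into allylic alcohol 3 and triethyl orthoacetate 4, and 3 into 3,4-dimethoxybenzaldehyde 1 and vinylmagnesium bromide 2. The rearrangement builds the two-carbon extension and the E-styrene in one step from a racemic alcohol. Wittig routes to the same chain favour the Z-olefin.

## Roads not taken

**Alternative 1: asymmetric Prins reaction to a trans-1,3-dioxane.**
- Cut: C2–C3, C1–O and the acetal carbon are all taken from formaldehyde.
- Forward key step: the skipped diene A1 reacts with two molecules of formaldehyde 20 under a confined chiral Brønsted acid of the imidodiphosphorimidate class to give dioxane A2, with the trans relationship derived from the E-olefin.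
- Merits: both stereocentres and the whole diol core arise in one catalytic step from an achiral diene. The chosen plan spends steps 4 to 9 on the same result, so this road is clearly shorter.
- Weak points:
  - A 1,2-disubstituted styrene with a para-methoxy group reacts through a long-lived benzylic cation, which favours stepwise closure and puts both trans fidelity and enantiocontrol at risk.
  - The skipped diene can slip into conjugation under acid, and its terminal vinyl group is a second site for formaldehyde.
  - The product is a methylene acetal. Its removal needs much harsher acid than a ketal, at a 4-methoxybenzylic C–O bond.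
  - The dimethoxyaryl group must still be attached to the terminal alkene by a Heck arylation or cross-metathesis.
- Comparison: the chosen plan sets against the better step count a C2 centre made by an aminocatalytic aldol with direct substrate-class precedent, a C1 centre whose trans outcome coincides with the more stable diequatorial product, and a ketal that leaves in weak aqueous acid.

**Alternative 2: late Z-selective hydroalumination–hydroxymethylation.**
- Cut: the bond from the side-chain α-carbon to the hydroxymethyl carbon, made last.
- Forward key step: diol 18 would be converted into its C1 triethylsilyl ether and C3 but-2-ynoate, A3. The aluminium hydride of step 11 would add hydride to the β-carbon, and the α-aluminated enoate would be trapped by formaldehyde 20 to give A4; desilylation would finish.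
- Merits: no Z-acid is ever activated, so the isomerisation risk of step 14 disappears. On this point the alternative is better than the chosen plan.
- Weak points:
  - The ester that must survive is the one a stoichiometric aluminium hydride can cleave by 1,2-reduction.
  - The C1 hydroxyl must be protected and released, adding steps.
  - Any loss falls on the most advanced intermediate.
  - It says nothing about the stereodiad, so a core synthesis is still needed.
- Comparison: the chosen plan runs the same reaction on the simple ester 19, where material is cheap, and accepts in exchange the acylation risk of step 14.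

**Alternative 3: dianion Ireland–Claisen with chirality transfer.**
- Cut: the C2–allyl bond, with transposition of the allylic ester.
- Forward key step: β-hydroxy ester A5 is deprotonated twice and silylated, then rearranges through a chair to acid A6. This forms the C2–CH2 bond and the E-styrene while the allylic C–O bond breaks. One reduction of A6 would give diol 18.
- Merits: C1 is made early by two-electron chemistry with assured configuration, both aryl groups come from simple aldehydes, and the route to 18 would be several steps shorter. In length and in certainty at C1 it is better than the chosen plan.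
- Weak points:
  - Two separately enantioenriched partners are needed, and they must be the matched pair.
  - The 1-(3,4-dimethoxyphenyl)allyl ester is doubly activated towards ionisation, so racemisation and 1,3-transposition to the cinnamyl ester compete before the rearrangement.
  - The β-oxido enolate can eliminate or undergo retro-aldol cleavage on warming.
  - The C2 configuration depends on enolate geometry and on chair versus boat.
- Comparison: the chosen plan uses one source of chirality and one catalytic step, has a key step indifferent to the configuration of its precursor at C1, and avoids the ionisable allylic ester.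

Key step: step 9

Remark: the hydrogen-bond-directed enamine model is assumed to hold for the diarylprolinol aldol of 7, so the D-proline-derived catalyst is specified for the (3R)-aldehyde 9; ethyl glyoxylate 8 is used as its commercial toluene solution and formaldehyde 20 is generated from paraformaldehyde.

## Route

Step 1
Reactants: 1 3,4-dimethoxybenzaldehyde; 2 vinylmagnesium bromide
Product: 3 1-(3,4-dimethoxyphenyl)prop-2-en-1-ol (racemic)
Conditions: THF, 0 → 23 °C; aq. NH4Cl
Reagents that add atoms: none
Why: Grignard 1,2-addition to an aryl aldehyde; the carbinol centre is racemic and is destroyed in step 2.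

Step 2
Reactants: 3 1-(3,4-dimethoxyphenyl)prop-2-en-1-ol; 4 triethyl orthoacetate
Product: 6 ethyl (E)-5-(3,4-dimethoxyphenyl)pent-4-enoate, via ketene acetal 5 (not isolated)
Conditions: 4 (neat, excess), EtCO2H (cat.), 135 °C, EtOH distilled off
Reagents that add atoms: none
Why: Johnson–Claisen rearrangement; alcohol exchange and loss of ethanol give ketene acetal 5, whose chair [3,3] shift places the aryl-bearing carbon substituent equatorial and so delivers the E-styrene; the weak carboxylic acid catalyst limits ionisation of the electron-rich allylic carbinol.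

Step 3
Reactants: 6 ethyl (E)-5-(3,4-dimethoxyphenyl)pent-4-enoate
Product: 7 (E)-5-(3,4-dimethoxyphenyl)pent-4-enal
Conditions: iBu2AlH, CH2Cl2, −78 °C; aq. potassium sodium tartrate
Reagents that add atoms: none
Why: Partial reduction of an ester by iBu2AlH at low temperature, where the tetrahedral aluminium hemiacetal persists until work-up; the isolated styrene is inert to the hydride.

Step 4
Reactants: 7 (E)-5-(3,4-dimethoxyphenyl)pent-4-enal; 8 ethyl glyoxylate
Product: 10 ethyl (2S,3S,5E)-6-(3,4-dimethoxyphenyl)-2-hydroxy-3-(hydroxymethyl)hex-5-enoate, via aldol aldehyde 9 (not isolated)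
Conditions: (R)-α,α-bis[3,5-bis(trifluoromethyl)phenyl]pyrrolidin-2-ylmethanol (10 mol %), MeCN, H2O, 23 °C; then EtOH, NaBH4, −20 °C; pH 7 phosphate buffer
Reagents that add atoms: none
Why: Enamine-catalysed cross-aldol of an aldehyde donor with the non-enolisable glyoxylate; the catalyst hydroxyl hydrogen-bonds to the acceptor and delivers it to one face of the E-enamine, so the D-proline-derived catalyst should give the anti (2S,3R)-aldehyde 9; cold borohydride reduction in the same flask fixes the epimerisable centre as C3 of 10, which is C2 of the target, while the carbinol centre of 10 is erased in step 9.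

Step 5
Reactants: 10 ethyl (2S,3S,5E)-6-(3,4-dimethoxyphenyl)-2-hydroxy-3-(hydroxymethyl)hex-5-enoate
Product: 11 ethyl (4S,5S)-5-[(E)-3-(3,4-dimethoxyphenyl)allyl]-2,2-dimethyl-1,3-dioxane-4-carboxylate (trans)
Conditions: 2-methoxypropene, pyridinium p-toluenesulfonate (cat.), CH2Cl2, 0 °C; Et3N
Reagents that add atoms: 2-methoxypropene, C=C(C)OC
Why: Kinetic ketalisation of a 1,3-diol; the enol ether adds to the primary hydroxyl and the mixed ketal closes onto the secondary one, which at 0 °C with a weak acid should outrun acid-catalysed lactonisation of the γ-hydroxy ester.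

Step 6
Reactants: 11 ethyl (4S,5S)-5-[(E)-3-(3,4-dimethoxyphenyl)allyl]-2,2-dimethyl-1,3-dioxane-4-carboxylate
Product: 12 (4S,5S)-5-[(E)-3-(3,4-dimethoxyphenyl)allyl]-2,2-dimethyl-1,3-dioxane-4-carboxylic acid
Conditions: LiOH·H2O, THF/H2O, 0 → 23 °C; aq. KHSO4 to pH 4, 0 °C
Reagents that add atoms: lithium hydroxide, [Li+].[OH-]
Why: Saponification of an ethyl ester; the ketal is stable to base and survives the brief cold acidification, and any epimerisation at C4 is harmless because that centre is erased in step 9.

Step 7
Reactants: 12 (4S,5S)-5-[(E)-3-(3,4-dimethoxyphenyl)allyl]-2,2-dimethyl-1,3-dioxane-4-carboxylic acid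
Product: 13 1,3-dioxoisoindolin-2-yl (4S,5S)-5-[(E)-3-(3,4-dimethoxyphenyl)allyl]-2,2-dimethyl-1,3-dioxane-4-carboxylate
Conditions: N-hydroxyphthalimide, N,N'-diisopropylcarbodiimide, 4-(dimethylamino)pyridine (cat.), CH2Cl2, 23 °C
Reagents that add atoms: N-hydroxyphthalimide, O=C1c2ccccc2C(=O)N1O
Why: Carbodiimide (Steglich-type) esterification gives the redox-active ester under neutral conditions that leave the ketal and the styrene untouched.

Step 8
Reactants: 14 4-bromoanisole
Product: 16 (4-methoxyphenyl)zinc chloride, via arylmagnesium bromide 15 (not isolated)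
Conditions: Mg, LiCl, THF, 23–40 °C; then ZnCl2, THF, 0 → 23 °C
Reagents that add atoms: zinc chloride, Cl[Zn]Cl
Why: Grignard formation followed by transmetalation to zinc gives an arylzinc reagent that is nucleophilic enough for nickel but does not add to esters or imides.

Step 9
Reactants: 13 1,3-dioxoisoindolin-2-yl (4S,5S)-5-[(E)-3-(3,4-dimethoxyphenyl)allyl]-2,2-dimethyl-1,3-dioxane-4-carboxylate; 16 (4-methoxyphenyl)zinc chloride
Product: 17 (4S,5S)-5-[(E)-3-(3,4-dimethoxyphenyl)allyl]-4-(4-methoxyphenyl)-2,2-dimethyl-1,3-dioxane (trans)
Conditions: 16 (3 equiv), NiCl2(glyme) (20 mol %), 4,4'-di-tert-butyl-2,2'-bipyridine (40 mol %), THF/DMF, 25 °C; aq. NH4Cl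
Reagents that add atoms: none
Why: A low-valent aryl–nickel species formed from NiCl2(glyme), the bipyridine and 16 transfers one electron to the phthalimide ester of 13, whose radical anion fragments to phthalimide anion, CO2 and the α-alkoxy radical at ring C4 (target C1). The radical is captured by divalent aryl–nickel, and the trivalent alkyl(aryl)nickel formed reductively eliminates to make the C4–aryl bond; the closest known reaction type is the nickel-catalysed decarboxylative Negishi arylation of N-hydroxyphthalimide esters, which includes α-alkoxy acids. No ring closes. The one new stereocentre, C4, is controlled by the existing C5 centre: the configuration of the carboxyl-bearing carbon is lost at the radical, and the bulky ligated nickel should bond on the ring face anti to the C5 arylallyl chain, which coincides with the diequatorial trans product, so 17 should be (4S,5S) from either C4 epimer of 13. The step needs trans over cis and capture at nickel faster than any other fate of the radical. The α-oxygen stabilises the radical, and only 4-exo or 5-endo closure onto the styrene is open to it. The reaction is thermal, so the E-olefin is not sensitised, and the arylzinc chloride leaves the ketal and aryl ethers alone.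

Step 10
Reactants: 17 (4S,5S)-5-[(E)-3-(3,4-dimethoxyphenyl)allyl]-4-(4-methoxyphenyl)-2,2-dimethyl-1,3-dioxane
Product: 18 (1S,2S)-2-[(E)-3-(3,4-dimethoxyphenyl)allyl]-1-(4-methoxyphenyl)propane-1,3-diol
Conditions: AcOH/THF/H2O (3:1:1), 35 °C
Reagents that add atoms: none
Why: Acid-catalysed ketal hydrolysis through the tertiary oxocarbenium ion at the acetal carbon; acetic acid is too weak to ionise the 4-methoxybenzylic C–O bond at a useful rate, and water is the only nucleophile present, so C1 should keep its configuration.

Step 11
Reactants: 19 ethyl but-2-ynoate; 20 formaldehyde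
Product: 22 ethyl (Z)-2-(hydroxymethyl)but-2-enoate, via α-aluminated enoate 21 (not isolated)
Conditions: iBu2AlH, (Me2N)3PO, THF, 0 °C; then 20 (from cracked paraformaldehyde), 0 → 23 °C; aq. potassium sodium tartrate
Reagents that add atoms: none
Why: Conjugate syn-hydroalumination of an alkynoate puts hydride on the β-carbon and aluminium on the α-carbon with the methyl group cis to the ester; the vinylalane 21 adds to formaldehyde with retention, which fixes the Z-geometry, a known Z-selective entry to Morita–Baylis–Hillman-type alcohols.

Step 12
Reactants: 22 ethyl (Z)-2-(hydroxymethyl)but-2-enoate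
Product: 23 ethyl (Z)-2-[(tert-butyldimethylsilyloxy)methyl]but-2-enoate
Conditions: tBuMe2SiCl, imidazole, DMF, 0 → 23 °C
Reagents that add atoms: tert-butyldimethylsilyl chloride, CC(C)(C)[Si](C)(C)Cl
Why: Standard silylation of a primary allylic alcohol; it masks the hydroxyl so that the acid cannot acylate itself in step 14.

Step 13
Reactants: 23 ethyl (Z)-2-[(tert-butyldimethylsilyloxy)methyl]but-2-enoate
Product: 24 (Z)-2-[(tert-butyldimethylsilyloxy)methyl]but-2-enoic acid
Conditions: LiOH·H2O, THF/MeOH/H2O, 23 °C; aq. KHSO4 to pH 4
Reagents that add atoms: lithium hydroxide, [Li+].[OH-]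
Why: Saponification at ambient temperature; hydroxide does not add reversibly to the trisubstituted enoate under these conditions, so the Z-geometry and the silyl ether should both survive.

Step 14
Reactants: 24 (Z)-2-[(tert-butyldimethylsilyloxy)methyl]but-2-enoic acid; 18 (1S,2S)-2-[(E)-3-(3,4-dimethoxyphenyl)allyl]-1-(4-methoxyphenyl)propane-1,3-diol
Product: 26 (2S,3S)-2-[(E)-3-(3,4-dimethoxyphenyl)allyl]-3-hydroxy-3-(4-methoxyphenyl)propyl (Z)-2-[(tert-butyldimethylsilyloxy)methyl]but-2-enoate, via mixed anhydride 25 (not isolated)
Conditions: 2,4,6-trichlorobenzoyl chloride, Et3N, toluene, 0 → 23 °C; then 18, 4-(dimethylamino)pyridine (0.3 equiv), toluene, 0 °C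
Reagents that add atoms: none
Why: Yamaguchi esterification; the hindered mixed anhydride 25 transfers only the enoyl group, the primary hydroxyl of 18 reacts well ahead of the hindered benzylic one when one equivalent of acid is used, and low temperature with little aminopyridine limits Z-to-E isomerisation by reversible conjugate addition.

Step 15
Reactants: 26 (2S,3S)-2-[(E)-3-(3,4-dimethoxyphenyl)allyl]-3-hydroxy-3-(4-methoxyphenyl)propyl (Z)-2-[(tert-butyldimethylsilyloxy)methyl]but-2-enoate
Product: 27 (2S,3S)-2-[(E)-3-(3,4-dimethoxyphenyl)allyl]-3-hydroxy-3-(4-methoxyphenyl)propyl (Z)-2-(hydroxymethyl)but-2-enoate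
Conditions: HF·pyridine, pyridine, THF, 0 → 23 °C
Reagents that add atoms: none
Why: Fluoride cleavage of a primary silyl ether; the pyridine-buffered medium is neither acidic enough to ionise the benzylic alcohol nor basic enough to drive acyl migration from the C3 to the C1 oxygen.

## Compound list

1 | 3,4-dimethoxybenzaldehyde | COc1ccc(C=O)cc1OC | starting material
2 | vinylmagnesium bromide | C=C[Mg]Br | starting material
3 | 1-(3,4-dimethoxyphenyl)prop-2-en-1-ol (racemic) | C=CC(O)c1ccc(OC)c(OC)c1 | intermediate
4 | triethyl orthoacetate | CCOC(C)(OCC)OCC | starting material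
5 | 4-[1-(1-ethoxyvinyloxy)prop-2-en-1-yl]-1,2-dimethoxybenzene (ketene acetal) | C=CC(OC(=C)OCC)c1ccc(OC)c(OC)c1 | intermediate
6 | ethyl (E)-5-(3,4-dimethoxyphenyl)pent-4-enoate | CCOC(=O)CC/C=C/c1ccc(OC)c(OC)c1 | intermediate
7 | (E)-5-(3,4-dimethoxyphenyl)pent-4-enal | O=CCC/C=C/c1ccc(OC)c(OC)c1 | intermediate
8 | ethyl glyoxylate | CCOC(=O)C=O | starting material
9 | ethyl (2S,3R,5E)-6-(3,4-dimethoxyphenyl)-3-formyl-2-hydroxyhex-5-enoate | O=C[C@H](C/C=C/c1ccc(OC)c(OC)c1)[C@H](O)C(=O)OCC | intermediate
10 | ethyl (2S,3S,5E)-6-(3,4-dimethoxyphenyl)-2-hydroxy-3-(hydroxymethyl)hex-5-enoate | OC[C@H](C/C=C/c1ccc(OC)c(OC)c1)[C@H](O)C(=O)OCC | intermediate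
11 | ethyl (4S,5S)-5-[(E)-3-(3,4-dimethoxyphenyl)allyl]-2,2-dimethyl-1,3-dioxane-4-carboxylate | CC1(C)OC[C@H](C/C=C/c2ccc(OC)c(OC)c2)[C@@H](C(=O)OCC)O1 | intermediate
12 | (4S,5S)-5-[(E)-3-(3,4-dimethoxyphenyl)allyl]-2,2-dimethyl-1,3-dioxane-4-carboxylic acid | CC1(C)OC[C@H](C/C=C/c2ccc(OC)c(OC)c2)[C@@H](C(=O)O)O1 | intermediate
13 | 1,3-dioxoisoindolin-2-yl (4S,5S)-5-[(E)-3-(3,4-dimethoxyphenyl)allyl]-2,2-dimethyl-1,3-dioxane-4-carboxylate | CC1(C)OC[C@H](C/C=C/c2ccc(OC)c(OC)c2)[C@@H](C(=O)ON2C(=O)c3ccccc3C2=O)O1 | intermediate
14 | 4-bromoanisole | COc1ccc(Br)cc1 | starting material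
15 | (4-methoxyphenyl)magnesium bromide | COc1ccc([Mg]Br)cc1 | intermediate
16 | (4-methoxyphenyl)zinc chloride | COc1ccc([Zn]Cl)cc1 | intermediate
17 | (4S,5S)-5-[(E)-3-(3,4-dimethoxyphenyl)allyl]-4-(4-methoxyphenyl)-2,2-dimethyl-1,3-dioxane | CC1(C)OC[C@H](C/C=C/c2ccc(OC)c(OC)c2)[C@@H](c2ccc(OC)cc2)O1 | intermediate
18 | (1S,2S)-2-[(E)-3-(3,4-dimethoxyphenyl)allyl]-1-(4-methoxyphenyl)propane-1,3-diol | OC[C@H](C/C=C/c1ccc(OC)c(OC)c1)[C@H](O)c1ccc(OC)cc1 | intermediate
19 | ethyl but-2-ynoate | CC#CC(=O)OCC | starting material
20 | formaldehyde (from paraformaldehyde) | C=O | starting material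
21 | ethyl (E)-2-(diisobutylalumanyl)but-2-enoate | C/C=C(/[Al](CC(C)C)CC(C)C)C(=O)OCC | intermediate
22 | ethyl (Z)-2-(hydroxymethyl)but-2-enoate | C/C=C(/CO)C(=O)OCC | intermediate
23 | ethyl (Z)-2-[(tert-butyldimethylsilyloxy)methyl]but-2-enoate | C/C=C(/CO[Si](C)(C)C(C)(C)C)C(=O)OCC | intermediate
24 | (Z)-2-[(tert-butyldimethylsilyloxy)methyl]but-2-enoic acid | C/C=C(/CO[Si](C)(C)C(C)(C)C)C(=O)O | intermediate
25 | (Z)-2-[(tert-butyldimethylsilyloxy)methyl]but-2-enoic 2,4,6-trichlorobenzoic anhydride | C/C=C(/CO[Si](C)(C)C(C)(C)C)C(=O)OC(=O)c1c(Cl)cc(Cl)cc1Cl | intermediate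
26 | (2S,3S)-2-[(E)-3-(3,4-dimethoxyphenyl)allyl]-3-hydroxy-3-(4-methoxyphenyl)propyl (Z)-2-[(tert-butyldimethylsilyloxy)methyl]but-2-enoate | C/C=C(/CO[Si](C)(C)C(C)(C)C)C(=O)OC[C@H](C/C=C/c1ccc(OC)c(OC)c1)[C@H](O)c1ccc(OC)cc1 | intermediate
27 | (2S,3S)-2-[(E)-3-(3,4-dimethoxyphenyl)allyl]-3-hydroxy-3-(4-methoxyphenyl)propyl (Z)-2-(hydroxymethyl)but-2-enoate | C/C=C(/CO)C(=O)OC[C@H](C/C=C/c1ccc(OC)c(OC)c1)[C@H](O)c1ccc(OC)cc1 | target

## Step count and least certain steps

Total steps: 15. Longest linear sequence: 11 (steps 1 to 7, 9, 10, 14, 15); step 8 and steps 11 to 13 are side branches.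

**Step 9 (key step).**
- What may go wrong: the α-alkoxy redox-active ester may be consumed before productive capture, by direct acyl substitution with the arylzinc or by reduction of the radical to the C–H compound. Facial discrimination at C4 may also be incomplete, because in a chair an equatorial C5 substituent is gauche to both faces of the neighbouring radical centre.
- Reserve measure: reversible ionisation at the 4-methoxybenzylic C–O bond under a mild Lewis acid could funnel material to the trans ketal. It is held back because the cation may eliminate.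
- Fallback: it sets out from ester 6 and returns at diol 18, forming the C1–C2 bond by polar chemistry.
  - Ester 6 would be saponified to (E)-5-(3,4-dimethoxyphenyl)pent-4-enoic acid F1.
  - N-Acylation of (S)-4-benzyloxazolidin-2-one with F1 (pivaloyl chloride, Et3N, LiCl, THF) would give (S)-4-benzyl-3-[(E)-5-(3,4-dimethoxyphenyl)pent-4-enoyl]oxazolidin-2-one F2.
  - MgCl2-catalysed soft enolisation (Et3N, Me3SiCl, EtOAc) with 4-methoxybenzaldehyde would give the silylated anti-aldol adduct (S)-4-benzyl-3-[(2R,3S)-2-[(E)-3-(3,4-dimethoxyphenyl)allyl]-3-(4-methoxyphenyl)-3-(trimethylsilyloxy)propanoyl]oxazolidin-2-one F3. The chelated Z-enolate is shielded by the benzyl group as in the alkylation of such imides.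
  - Brief methanolysis (citric acid, MeOH) would free the aldol (S)-4-benzyl-3-[(2R,3S)-2-[(E)-3-(3,4-dimethoxyphenyl)allyl]-3-hydroxy-3-(4-methoxyphenyl)propanoyl]oxazolidin-2-one F4.
  - LiBH4 in wet THF would cleave the auxiliary reductively to diol 18.

**Step 4.**
- What may go wrong: intramolecular transesterification of the new primary hydroxyl onto the ethyl ester during reduction or work-up would remove the free 1,3-diol that step 5 needs. Homo-aldolisation of 7 is a secondary concern.
- Fallback: it sets out from diol ester 10, or its crude mixture, and returns at acid 12, using the lactone instead of avoiding it.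
  - Catalytic p-toluenesulfonic acid in CH2Cl2 would drive the material to (3S,4S)-4-[(E)-3-(3,4-dimethoxyphenyl)allyl]-3-hydroxydihydrofuran-2(3H)-one F5.
  - Acid-catalysed ring-opening ketalisation with 2,2-dimethoxypropane in MeOH (camphorsulfonic acid, cat.) would give methyl (4S,5S)-5-[(E)-3-(3,4-dimethoxyphenyl)allyl]-2,2-dimethyl-1,3-dioxane-4-carboxylate F6.
  - Saponification as in step 6 would give 12.

**Step 14.**
- What may go wrong: the activated Z-acyl species may isomerise to the more stable E-form through reversible conjugate addition of the nucleophilic catalyst, and acylation may spill onto the secondary hydroxyl.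
- Fallback: it sets out from diol 18 and returns at 26 without ever activating the acid as an acyl electrophile.
  - Primary-selective sulfonylation (p-toluenesulfonyl chloride, pyridine, 0 °C) would give (2S,3S)-2-[(E)-3-(3,4-dimethoxyphenyl)allyl]-3-hydroxy-3-(4-methoxyphenyl)propyl 4-methylbenzenesulfonate F7.
  - SN2 displacement by the preformed cesium salt of acid 24 (from Cs2CO3; DMF, 50 °C) would give 26.

**Step 11.**
- What may go wrong: 1,2-reduction of the ester carbonyl may compete, and the aluminium intermediate may lose its geometry through its allenolate form before formaldehyde is trapped.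
- Fallback: it sets out from 19 and returns at 22.
  - Syn-hydrostannation with Bu3SnH under Pd(PPh3)4 (a zerovalent palladium catalyst) would give ethyl (E)-2-(tributylstannyl)but-2-enoate F8.
  - Iododestannylation with I2 would give ethyl (E)-2-iodobut-2-enoate F9 with retention.
  - Stille coupling of F9 with (tributylstannyl)methanol (Pd(PPh3)4, dioxane, 80 °C) would install the hydroxymethyl group with retention to give 22.

## Further compounds

F1 | step 9 | (E)-5-(3,4-dimethoxyphenyl)pent-4-enoic acid | OC(=O)CC/C=C/c1ccc(OC)c(OC)c1
F2 | step 9 | (S)-4-benzyl-3-[(E)-5-(3,4-dimethoxyphenyl)pent-4-enoyl]oxazolidin-2-one | O=C(CC/C=C/c1ccc(OC)c(OC)c1)N1[C@@H](Cc2ccccc2)COC1=O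
F3 | step 9 | (S)-4-benzyl-3-[(2R,3S)-2-[(E)-3-(3,4-dimethoxyphenyl)allyl]-3-(4-methoxyphenyl)-3-(trimethylsilyloxy)propanoyl]oxazolidin-2-one | O=C([C@H](C/C=C/c1ccc(OC)c(OC)c1)[C@H](O[Si](C)(C)C)c1ccc(OC)cc1)N1[C@@H](Cc2ccccc2)COC1=O
F4 | step 9 | (S)-4-benzyl-3-[(2R,3S)-2-[(E)-3-(3,4-dimethoxyphenyl)allyl]-3-hydroxy-3-(4-methoxyphenyl)propanoyl]oxazolidin-2-one | O=C([C@H](C/C=C/c1ccc(OC)c(OC)c1)[C@H](O)c1ccc(OC)cc1)N1[C@@H](Cc2ccccc2)COC1=O
F5 | step 4 | (3S,4S)-4-[(E)-3-(3,4-dimethoxyphenyl)allyl]-3-hydroxydihydrofuran-2(3H)-one (cis) | O1C[C@H](C/C=C/c2ccc(OC)c(OC)c2)[C@H](O)C1=O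
F6 | step 4 | methyl (4S,5S)-5-[(E)-3-(3,4-dimethoxyphenyl)allyl]-2,2-dimethyl-1,3-dioxane-4-carboxylate | CC1(C)OC[C@H](C/C=C/c2ccc(OC)c(OC)c2)[C@@H](C(=O)OC)O1
F7 | step 14 | (2S,3S)-2-[(E)-3-(3,4-dimethoxyphenyl)allyl]-3-hydroxy-3-(4-methoxyphenyl)propyl 4-methylbenzenesulfonate | Cc1ccc(cc1)S(=O)(=O)OC[C@H](C/C=C/c1ccc(OC)c(OC)c1)[C@H](O)c1ccc(OC)cc1
F8 | step 11 | ethyl (E)-2-(tributylstannyl)but-2-enoate | C/C=C(/[Sn](CCCC)(CCCC)CCCC)C(=O)OCC
F9 | step 11 | ethyl (E)-2-iodobut-2-enoate | C/C=C(/I)C(=O)OCC
A1 | alternative 1 | (E)-1-(4-methoxyphenyl)penta-1,4-diene | C=CC/C=C/c1ccc(OC)cc1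
A2 | alternative 1 | (4S,5S)-5-allyl-4-(4-methoxyphenyl)-1,3-dioxane (trans) | C=CC[C@H]1COCO[C@@H]1c1ccc(OC)cc1
A3 | alternative 2 | (2S,3S)-2-[(E)-3-(3,4-dimethoxyphenyl)allyl]-3-(4-methoxyphenyl)-3-(triethylsilyloxy)propyl but-2-ynoate | CC#CC(=O)OC[C@H](C/C=C/c1ccc(OC)c(OC)c1)[C@H](O[Si](CC)(CC)CC)c1ccc(OC)cc1
A4 | alternative 2 | (2S,3S)-2-[(E)-3-(3,4-dimethoxyphenyl)allyl]-3-(4-methoxyphenyl)-3-(triethylsilyloxy)propyl (Z)-2-(hydroxymethyl)but-2-enoate | C/C=C(/CO)C(=O)OC[C@H](C/C=C/c1ccc(OC)c(OC)c1)[C@H](O[Si](CC)(CC)CC)c1ccc(OC)cc1
A5 | alternative 3 | (R)-1-(3,4-dimethoxyphenyl)allyl (S)-3-hydroxy-3-(4-methoxyphenyl)propanoate | C=C[C@@H](OC(=O)C[C@H](O)c1ccc(OC)cc1)c1ccc(OC)c(OC)c1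
A6 | alternative 3 | (2R,3S)-2-[(E)-3-(3,4-dimethoxyphenyl)allyl]-3-hydroxy-3-(4-methoxyphenyl)propanoic acid | OC(=O)[C@H](C/C=C/c1ccc(OC)c(OC)c1)[C@H](O)c1ccc(OC)cc1
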